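## Analysis of the target

The target (33) is an unbranched phlorethol-type heptamer: seven benzene rings, lettered A to G from the 2,4,6-trihydroxyphenyl end, joined only by six diaryl ether oxygens and carrying eighteen free phenolic hydroxyls. There are no stereocentres and no ring fusions, so the whole problem is constitutional: which oxygen on which ring is an ether. Rings B, D and F are 3,5-dihydroxy-1,4-dioxygenated (ether oxygen on C1 toward ring A and on C4 toward ring G). Rings C and E are pentaoxygenated, with ether oxygens on the adjacent carbons C1 and C6 and hydroxyls on C3, C4 and C5; ring G is a 3,4,5-trihydroxyphenyl ether. Four ether carbons (A C1, B C4, D C4, F C4) lie between two oxygen-bearing carbons and two more (C C6, E C6) between an aryloxy and a hydroxy carbon, and the finished molecule has no electron-withdrawing group to help substitution on any ring. The free polyphenol is oxidised easily by air, above all in base, so every hydroxyl stays masked until a last, neutral deprotection; the diaryl ethers themselves are robust. The strategy rests on ring A: C2, C4 and C6 carry hydroxyls and C1, between C2 and C6, carries the oxygen to ring B, which is the pattern left when a 3,5-dioxohexanoate chain with an aryloxy group on its terminal carbon folds that carbon onto the ester carbon. The most hindered ether of ring A is then never made on an arene; it starts as a primary alkyl aryl ether on the unhindered C1 hydroxyl of ring B.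

## Retrosynthetic reasoning

**33 from 32.** The last cut removes sixteen O–benzyl bonds. In 32 all hydroxyls of rings B to G and the C4 hydroxyl of ring A are benzyl ethers; only the C2 and C6 hydroxyls of ring A are free. Benzyl is chosen because hydrogenolysis needs no acid, base or oxidant, which suits an air-sensitive polyphenol, and because diaryl ethers survive it.

**32 from 30 (ring A bond C1–C2).** Ring A is opened between the ether carbon C1 and the hydroxyl carbon C2. This is the only cut that turns all three ring A oxygens into chain carbonyls and leaves the ether oxygen on an sp3 carbon. The forward reaction is a Claisen closure of chain carbon C6 onto the ester carbon C1. The chain is not used as the free diketo ester under excess amide base: there the protons between the carbonyls go first, the ester becomes part of an enolate and stops being an electrophile, and the C5 enolate oxygen can close onto the ester to give an acidic 4-hydroxypyranone whose anion does not reopen. The C3 carbonyl is therefore carried as its benzyl enol ether (30). The ester then stays an electrophile, C1 and C4 are held cis on the C2=C3 double bond, and any O-closure gives a neutral pyranone that alkoxide reopens. The aryloxy group on C6 brings the acidity of C6–H close to that of C4–H, so an alkoxide base is enough. The cyclohexenedione 31 formed first enolises to the arene.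

**30 from 26 and 28 (chain bond C4–C5).** The chain is cut between C4 and C5, giving the aryloxyacetyl unit as the N-methoxy-N-methylamide 26 and the four-carbon unit as the benzyl enol ether 28 of an acetoacetate. The γ-dienolate 29 of 28 must add once to 26; the amide holds the adduct until quench.

**26 from 24 and 25 (ring B oxygen to CH2).** The O–CH2 bond is cut, leaving the hexamer phenol 24 with its one free hydroxyl on C1 of ring B, between two ring hydrogens, and the chloroacetamide 25. This is an unhindered phenol alkylation.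

**24 from 21 and 9 (ether at ring B C4), through 22 and 23.** Each remaining diaryl ether is cut on the side of the ring nearer ring A, so that this ring comes from a bromobenzaldehyde. The formyl group does two things: it activates the flanked bromide for copper-mediated substitution by the phenol, and after peracid oxidation (formate 23) it becomes the next phenol, here the C1 hydroxyl of ring B. Ring B is the 4-bromo-3,5-bis(benzyloxy) aldehyde 9 and the nucleophile is the pentamer phenol 21.

**21 from 18 and 5 (ether at ring C C6), through 19 and 20.** Ring C comes from the 2-bromo-3,4,5-tris(benzyloxy) aldehyde 5. Its bromide is ortho to the formyl group, the best-activated arrangement for copper, and its formyl carbon becomes C1 of ring C, which carries the phenol after oxidation. All five oxygens of ring C are thus in place without any hydroxylation of the ring.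

**18 from 15 and 9, 15 from 12 and 5, 12 from 4 and 9.** The same two cuts repeat for rings D, E and F with the same two building blocks (through 16 and 17, 13 and 14, 10 and 11). The chain ends at the ring G phenol 4.

**Building blocks.** Phenol 4 and bromide 5 both come from aldehyde 2, the tribenzyl ether of 1. Bromide 9 comes from ester 6 by benzylation (7), reduction (8) and oxidation. Enol ether 28 comes from the methyl enol ether 27 by alkoxy exchange.

## Alternatives that were turned down

**Alternative 1:** The three ether oxygens on C1 of rings C, E and G would each be traced back to an aryl ester, giving the permethylated tris-ester A1. Rings C, E and G are there benzoyl groups on the C4 oxygens of rings B, D and F. In the forward step a zerovalent nickel catalyst with a chelating bis(dicyclohexylphosphino)thiophene ligand would insert into each C(acyl)–O bond, lose carbon monoxide and reductively eliminate, giving the octadecamethyl ether A2.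
- For it: esters form easily even on a phenol flanked by two alkoxy groups, the acyl parts are gallic acid derivatives, and three of the six ethers, the two most congested among them, would appear in one operation. On convergence and step count for rings B to G it is stronger than the route chosen.
- Against it: the contraction is a high-temperature reaction of simple aryl esters. Here it must happen three times in one molecule, on electron-rich acyl arenes of which two carry an ortho aryloxy group, with a 2,6-dioxygenated phenoxide on nickel eliminating into a tri-ortho-substituted ether. Each incomplete event leaves an ester-containing congener of almost the same size and polarity, and free carbon monoxide slows the catalyst. The other three ethers, including the one on ring A, still need another method. Eighteen methyl ethers must finally be cleaved with a strong Lewis acid, which is rougher on the polyphenol than hydrogenolysis.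
- Comparison: the chosen strategy gives up this convergence. It offers ether formations of an established kind that can be checked one ring at a time, a neutral final deprotection, and a ring A ether that needs no arene coupling.

**Alternative 2:** Both ether bonds of ring F would be cut, leaving the ruthenium complex A3 of 2,5-dichloro-1,3-bis(benzyloxy)benzene (cyclopentadienylruthenium hexafluorophosphate, divalent ruthenium), the benzylated ring A to ring E pentamer phenol A4, and the phenol 4 of the present route. In one pot the phenoxide of A4 would displace the unflanked chloride and the phenoxide of 4 the flanked one, giving A5, the ruthenium complex of the octadecabenzyl ether, from which the metal is removed afterwards.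
- For it: π-complexation to the cationic metal makes even alkoxy-substituted chloroarenes open to nucleophilic aromatic substitution near room temperature and tolerates ortho substituents, and it joins two large fragments late. On mildness of the ether-forming event it is stronger than copper at 90 to 110 °C.
- Against it: the metal is stoichiometric, and complexation and decomplexation add steps. The order of the two substitutions must be complete although the first nucleophile is itself a flanked phenoxide (ring E C6), so the steric preference for the open chloride is eroded. An η6-bound metal on a product with six other electron-rich rings can move to another ring on warming. The method also solves ring F only: A4 already contains the ring A ether and both tri-ortho ethers (B–C, D–E), which must come from other chemistry.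
- Comparison: the chosen strategy uses one catalytic base-metal coupling throughout and removes the ring A problem by construction.

**Alternative 3:** Ring C would be grown from a four-membered ring, cutting its C6–C1 bond. Squaric acid dibenzyl ester A6 would take up a (Z)-2-aryloxyvinyl organometallic made from the ring A–B dimer and be protected, giving the 4-(methoxymethoxy)cyclobutenone A7. Thermolysis would open it to a dienylketene that closes by 6π electrocyclisation and enolises to the trimer phenol A8, free only at C6 of ring C.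
- For it: all five oxygens of ring C are placed with complete regiocontrol under neutral thermal conditions, and the one free hydroxyl is the one needed for ring D. On certainty of the ring C substitution pattern it is stronger than any coupling to a pre-formed pentaoxygenated ring.
- Against it: it needs a configurationally defined β-aryloxyvinyl organometallic derived from a dimer whose own A–B ether is the doubly flanked one. One pass builds one ring, so ring E needs a second pass of addition, protection, thermolysis and protecting-group exchange. Rings D, F and G and their ethers remain.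
- Comparison: the chosen route takes the pentaoxygenated pattern of rings C and E ready-made from bromide 5, one step from 2, so building these rings de novo buys certainty at a high price in steps. The chosen strategy keeps ring construction for ring A, where it removes the worst carbon–oxygen bond.

Key step: step 20

Remark on numbering: on each of rings B to G, C1 is the carbon whose ether oxygen points toward ring A; on ring A, C1 carries the ether oxygen. Chain atoms of 30 run from the ester carbon (C1) to the aryloxy-bearing carbon (C6).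

Assumption: 1, 6, 25 and 27 are purchased. The copper couplings, the ring closure and the hydrogenolysis are run with exclusion of air, because the phenoxides and the final polyphenol oxidise easily.

## Route

Step 1
Reactants: 1 3,4,5-trihydroxybenzaldehyde
Product: 2 3,4,5-tris(benzyloxy)benzaldehyde
Conditions: BnBr, K2CO3, DMF, 60 °C
Reagents that add atoms: benzyl bromide, BrCc1ccccc1
Why: Williamson etherification of the three phenols; the aldehyde has no α-hydrogen and is inert to carbonate.

Step 2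
Reactants: 2 3,4,5-tris(benzyloxy)benzaldehyde
Product: 4 3,4,5-tris(benzyloxy)phenol, via aryl formate 3 (not isolated)
Conditions: mCPBA, CH2Cl2, 0 °C to rt; then K2CO3 (cat.), MeOH, rt
Reagents that add atoms: 3-chloroperoxybenzoic acid (mCPBA), OOC(=O)c1cccc(Cl)c1
Why: Baeyer–Villiger oxidation in which the aryl group migrates because of its para benzyloxy donor; the formate 3 is cleaved by methanol under carbonate catalysis.

Step 3
Reactants: 2 3,4,5-tris(benzyloxy)benzaldehyde
Product: 5 2-bromo-3,4,5-tris(benzyloxy)benzaldehyde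
Conditions: NBS, MeCN, rt to 50 °C
Reagents that add atoms: N-bromosuccinimide, O=C1CCC(=O)N1Br
Why: Electrophilic aromatic bromination; the only open positions (C2 and C6) are equivalent, the first bromine deactivates the ring against a second, and the benzyl phenyl rings are not activated.

Step 4
Reactants: 6 methyl 4-bromo-3,5-dihydroxybenzoate
Product: 7 methyl 3,5-bis(benzyloxy)-4-bromobenzoate
Conditions: BnBr, K2CO3, DMF, 60 °C
Reagents that add atoms: benzyl bromide, BrCc1ccccc1
Why: Williamson etherification of both phenols; the methyl ester and the aryl bromide are inert.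

Step 5
Reactants: 7 methyl 3,5-bis(benzyloxy)-4-bromobenzoate
Product: 8 [3,5-bis(benzyloxy)-4-bromophenyl]methanol
Conditions: iBu2AlH, CH2Cl2, −78 to 0 °C; aq. potassium sodium tartrate
Reagents that add atoms: none
Why: Hydride reduction of the ester to the primary alcohol; the aluminium hydride leaves the aryl bromide and the benzyl ethers untouched at this temperature.

Step 6
Reactants: 8 [3,5-bis(benzyloxy)-4-bromophenyl]methanol
Product: 9 3,5-bis(benzyloxy)-4-bromobenzaldehyde
Conditions: MnO2 (activated), CH2Cl2, rt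
Reagents that add atoms: none
Why: Selective oxidation of a benzylic alcohol that stops at the aldehyde.

Step 7
Reactants: 4 3,4,5-tris(benzyloxy)phenol; 9 3,5-bis(benzyloxy)-4-bromobenzaldehyde
Product: 10 3,5-bis(benzyloxy)-4-[3,4,5-tris(benzyloxy)phenoxy]benzaldehyde (rings F–G)
Conditions: CuI (10 mol %), picolinic acid (20 mol %), K3PO4, DMSO, 90 °C, Ar
Reagents that add atoms: none
Why: Ullmann-type copper-catalysed C–O coupling; the para formyl group activates the bromide although two benzyloxy groups flank it, picolinic acid is a ligand suited to hindered diaryl ethers, and the phenoxide of 4 is unhindered.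

Step 8
Reactants: 10 ring F–G aldehyde
Product: 12 3,5-bis(benzyloxy)-4-[3,4,5-tris(benzyloxy)phenoxy]phenol (F–G phenol, free hydroxyl on C1 of ring F), via aryl formate 11 (not isolated)
Conditions: mCPBA, CH2Cl2, 0 °C to rt; then K2CO3 (cat.), MeOH, rt
Reagents that add atoms: 3-chloroperoxybenzoic acid (mCPBA), OOC(=O)c1cccc(Cl)c1
Why: Baeyer–Villiger oxidation with aryl migration supported by the para aryloxy oxygen, then methanolysis of the formate; benzyl and diaryl ethers are inert to the peracid under these conditions.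

Step 9
Reactants: 12 F–G phenol; 5 2-bromo-3,4,5-tris(benzyloxy)benzaldehyde
Product: 13 3,4,5-tris(benzyloxy)-2-{3,5-bis(benzyloxy)-4-[3,4,5-tris(benzyloxy)phenoxy]phenoxy}benzaldehyde (rings E–G)
Conditions: CuI (10 mol %), picolinic acid (20 mol %), K3PO4, DMSO, 90 °C, Ar
Reagents that add atoms: none
Why: Ullmann-type coupling of an unhindered phenol with a bromide ortho to a formyl group, the arrangement most strongly activated in copper-mediated ether synthesis (as with 2-bromo-3,4,5-trialkoxybenzoyl compounds).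

Step 10
Reactants: 13 ring E–G aldehyde
Product: 15 3,4,5-tris(benzyloxy)-2-{3,5-bis(benzyloxy)-4-[3,4,5-tris(benzyloxy)phenoxy]phenoxy}phenol (E–G phenol, free hydroxyl on C1 of ring E), via aryl formate 14 (not isolated)
Conditions: mCPBA, CH2Cl2, 0 °C to rt; then K2CO3 (cat.), MeOH, rt
Reagents that add atoms: 3-chloroperoxybenzoic acid (mCPBA), OOC(=O)c1cccc(Cl)c1
Why: Baeyer–Villiger oxidation; the migrating ring has an ortho aryloxy and a para benzyloxy donor, so aryl migration is favoured over hydride migration; the formate is cleaved by methanol.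

Step 11
Reactants: 15 E–G phenol; 9 3,5-bis(benzyloxy)-4-bromobenzaldehyde
Product: 16 3,5-bis(benzyloxy)-4-(aryloxy)benzaldehyde in which the aryloxy group is the phenoxy residue of 15 (rings D–G)
Conditions: CuI (20 mol %), picolinic acid (40 mol %), K3PO4, DMSO, 100 °C, Ar
Reagents that add atoms: none
Why: Ullmann-type coupling that gives a tri-ortho-substituted ether (one ortho aryloxy group on the phenol, two ortho benzyloxy groups on the bromide); para-formyl activation and the hindered-ether ligand make it defensible, at higher loading and temperature than step 7.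

Step 12
Reactants: 16 ring D–G aldehyde
Product: 18 3,5-bis(benzyloxy)-4-(aryloxy)phenol, aryloxy being the phenoxy residue of 15 (D–G phenol, free hydroxyl on C1 of ring D), via aryl formate 17 (not isolated)
Conditions: mCPBA, CH2Cl2, 0 °C to rt; then K2CO3 (cat.), MeOH, rt
Reagents that add atoms: 3-chloroperoxybenzoic acid (mCPBA), OOC(=O)c1cccc(Cl)c1
Why: Baeyer–Villiger oxidation with aryl migration (para aryloxy donor) and formate methanolysis, as in step 8.

Step 13
Reactants: 18 D–G phenol; 5 2-bromo-3,4,5-tris(benzyloxy)benzaldehyde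
Product: 19 3,4,5-tris(benzyloxy)-2-(aryloxy)benzaldehyde, aryloxy being the phenoxy residue of 18 (rings C–G)
Conditions: CuI (10 mol %), picolinic acid (20 mol %), K3PO4, DMSO, 90 °C, Ar
Reagents that add atoms: none
Why: Ullmann-type coupling of an unhindered phenol with the ortho-formyl-activated bromide, as in step 9.

Step 14
Reactants: 19 ring C–G aldehyde
Product: 21 3,4,5-tris(benzyloxy)-2-(aryloxy)phenol, aryloxy being the phenoxy residue of 18 (C–G phenol, free hydroxyl on C1 of ring C), via aryl formate 20 (not isolated)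
Conditions: mCPBA, CH2Cl2, 0 °C to rt; then K2CO3 (cat.), MeOH, rt
Reagents that add atoms: 3-chloroperoxybenzoic acid (mCPBA), OOC(=O)c1cccc(Cl)c1
Why: Baeyer–Villiger oxidation with aryl migration (ortho aryloxy and para benzyloxy donors) and formate methanolysis, as in step 10.

Step 15
Reactants: 21 C–G phenol; 9 3,5-bis(benzyloxy)-4-bromobenzaldehyde
Product: 22 3,5-bis(benzyloxy)-4-(aryloxy)benzaldehyde, aryloxy being the phenoxy residue of 21 (rings B–G)
Conditions: CuI (20 mol %), picolinic acid (40 mol %), K3PO4, DMSO, 100 °C, Ar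
Reagents that add atoms: none
Why: Ullmann-type coupling to a tri-ortho-substituted ether as in step 11, relying on para-formyl activation of the flanked bromide.

Step 16
Reactants: 22 ring B–G aldehyde
Product: 24 hexamer phenol: 3,5-bis(benzyloxy)-4-(aryloxy)phenol, aryloxy being the phenoxy residue of 21 (fifteen benzyl ethers, free hydroxyl on C1 of ring B), via aryl formate 23 (not isolated)
Conditions: mCPBA, CH2Cl2, 0 °C to rt; then K2CO3 (cat.), MeOH, rt
Reagents that add atoms: 3-chloroperoxybenzoic acid (mCPBA), OOC(=O)c1cccc(Cl)c1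
Why: Baeyer–Villiger oxidation with aryl migration and formate methanolysis, as in steps 8 and 12.

Step 17
Reactants: 24 hexamer phenol; 25 2-chloro-N-methoxy-N-methylacetamide
Product: 26 N-methoxy-N-methyl-2-(aryloxy)acetamide, aryloxy being the phenoxy residue of 24
Conditions: K2CO3, NaI (cat.), DMF, 60 °C
Reagents that add atoms: none
Why: Williamson alkylation (SN2) of an unhindered phenoxide with an α-halo amide, iodide catalysis; this makes the future ring A ether as a primary alkyl aryl ether.

Step 18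
Reactants: 27 methyl (E)-3-methoxybut-2-enoate
Product: 28 methyl (E)-3-(benzyloxy)but-2-enoate
Conditions: BnOH, TsOH·H2O (cat.), toluene, 110 °C, MeOH distilled off
Reagents that add atoms: benzyl alcohol, OCc1ccccc1
Why: Acid-catalysed alkoxy exchange of a β-alkoxy enoate (C-protonation, mixed ketal, loss of methanol), driven by removal of methanol and giving the more stable E isomer. Ester exchange is slower at this vinylogous carbonate and would be harmless, since that alkoxy group is lost in step 20.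

Step 19
Reactants: 28 methyl (E)-3-(benzyloxy)but-2-enoate; 26 aryloxyacetyl N-methoxy-N-methylamide
Product: 30 methyl (E)-6-(aryloxy)-3-(benzyloxy)-5-oxohex-2-enoate, aryloxy being the phenoxy residue of 24 (the methyl 6-aryloxy-3,5-dioxohexanoate with its C3 carbonyl held as benzyl enol ether), via lithium dienolate 29 (not isolated)
Conditions: LiN(iPr)2, THF, −78 °C; then 26, −78 to −40 °C; aq. NH4Cl
Reagents that add atoms: none
Why: Vinylogous Claisen-type acylation: the amide base removes a γ-proton of 28 and the 1,3-dioxygenated dienolate 29 reacts at its γ-terminus, as such alkoxy dienolates do. The N-methoxy-N-methylamide holds the adduct as a chelated tetrahedral intermediate until quench, so there is no second addition; any Z isomer equilibrates under the conditions of step 20.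

Step 20
Reactants: 30 methyl (E)-6-(aryloxy)-3-(benzyloxy)-5-oxohex-2-enoate
Product: 32 heptamer 2-(aryloxy)-5-(benzyloxy)benzene-1,3-diol, aryloxy being the phenoxy residue of 24 (ring A with free hydroxyls on C2 and C6 and a benzyl ether on C4; sixteen benzyl ethers), via cyclohexenedione 31 (not isolated)
Conditions: KOtBu, BnOH, THF (high dilution), 50 °C, Ar; then aq. HCl
Reagents that add atoms: none
Why: Alkoxide deprotonates the chain reversibly at C4 and at C6; the C6 enolate, an α-aryloxy ketone enolate, adds to the ester carbon C1 held cis to C4 on the C2=C3 double bond, and loss of methoxide gives cyclohexenedione 31, which enolises twice to the resorcinol diphenoxide. The closest known reaction type is the base-mediated Claisen cyclisation of 3-alkoxy-5-oxohex-2-enoates (ring-opened 4-alkoxypyran-2-ones) to 5-alkoxyresorcinols, together with the polyketide-type Claisen closure of 3,5,7-trioxoalkanoates to acylphloroglucinols. Ring A closes in a 6-exo-trig Claisen (Dieckmann-like) mode by forming the bond between chain C6 and C1, that is ring A C1–C2; no stereocentre remains in the product. The selectivity needed is C-acylation through C6 in preference to O-acylation by the C5 enolate oxygen; closure from C4 would need a four-membered ring and does not compete. Three features of the substrate secure this: the enol ether keeps the ester from becoming a β-keto ester enolate, the aryloxy group raises the acidity of C6–H close to that of C4–H, and the product of O-closure is a neutral 4-alkoxypyranone that alkoxide reopens, whereas aromatisation to the diphenoxide is irreversible. An alkoxide rather than an amide base keeps the chain as a monoanion, since the C4,C6-dianion would again carry the ester as an enolate. Benzyl alcohol in excess makes any alkoxide exchange at the enol ether carbon degenerate, and dilution suppresses intermolecular condensation.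

Step 21
Reactants: 32 heptamer with sixteen benzyl ethers
Product: 33 target CNP0292517.0
Conditions: H2 (1 atm), Pd/C (10 wt % palladium on carbon), THF/MeOH, rt; filtered and concentrated under Ar
Reagents that add atoms: none
Why: Hydrogenolysis of all sixteen aryl benzyl ethers under neutral conditions; diaryl ethers and the arene rings are not reduced under these conditions.

## Compound list

1 | 3,4,5-trihydroxybenzaldehyde | O=Cc1cc(O)c(O)c(O)c1 | starting material
2 | 3,4,5-tris(benzyloxy)benzaldehyde | O=Cc1cc(OCc9ccccc9)c(OCc9ccccc9)c(OCc9ccccc9)c1 | intermediate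
3 | 3,4,5-tris(benzyloxy)phenyl formate | O=COc1cc(OCc9ccccc9)c(OCc9ccccc9)c(OCc9ccccc9)c1 | intermediate (not isolated)
4 | 3,4,5-tris(benzyloxy)phenol (ring G) | Oc1cc(OCc9ccccc9)c(OCc9ccccc9)c(OCc9ccccc9)c1 | intermediate
5 | 2-bromo-3,4,5-tris(benzyloxy)benzaldehyde | O=Cc1cc(OCc9ccccc9)c(OCc9ccccc9)c(OCc9ccccc9)c1Br | intermediate
6 | methyl 4-bromo-3,5-dihydroxybenzoate | COC(=O)c1cc(O)c(Br)c(O)c1 | starting material
7 | methyl 3,5-bis(benzyloxy)-4-bromobenzoate | COC(=O)c1cc(OCc9ccccc9)c(Br)c(OCc9ccccc9)c1 | intermediate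
8 | [3,5-bis(benzyloxy)-4-bromophenyl]methanol | OCc1cc(OCc9ccccc9)c(Br)c(OCc9ccccc9)c1 | intermediate
9 | 3,5-bis(benzyloxy)-4-bromobenzaldehyde | O=Cc1cc(OCc9ccccc9)c(Br)c(OCc9ccccc9)c1 | intermediate
10 | 3,5-bis(benzyloxy)-4-[3,4,5-tris(benzyloxy)phenoxy]benzaldehyde (rings F–G) | O=Cc4cc(OCc9ccccc9)c(Oc5cc(OCc9ccccc9)c(OCc9ccccc9)c(OCc9ccccc9)c5)c(OCc9ccccc9)c4 | intermediate
11 | 3,5-bis(benzyloxy)-4-[3,4,5-tris(benzyloxy)phenoxy]phenyl formate | O=COc4cc(OCc9ccccc9)c(Oc5cc(OCc9ccccc9)c(OCc9ccccc9)c(OCc9ccccc9)c5)c(OCc9ccccc9)c4 | intermediate (not isolated)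
12 | 3,5-bis(benzyloxy)-4-[3,4,5-tris(benzyloxy)phenoxy]phenol (F–G phenol) | Oc4cc(OCc9ccccc9)c(Oc5cc(OCc9ccccc9)c(OCc9ccccc9)c(OCc9ccccc9)c5)c(OCc9ccccc9)c4 | intermediate
13 | 3,4,5-tris(benzyloxy)-2-{3,5-bis(benzyloxy)-4-[3,4,5-tris(benzyloxy)phenoxy]phenoxy}benzaldehyde (rings E–G) | O=Cc4cc(OCc9ccccc9)c(OCc9ccccc9)c(OCc9ccccc9)c4Oc4cc(OCc9ccccc9)c(Oc5cc(OCc9ccccc9)c(OCc9ccccc9)c(OCc9ccccc9)c5)c(OCc9ccccc9)c4 | intermediate
14 | formate ester of 15 (formyloxy on C1 of ring E) | O=COc4cc(OCc9ccccc9)c(OCc9ccccc9)c(OCc9ccccc9)c4Oc4cc(OCc9ccccc9)c(Oc5cc(OCc9ccccc9)c(OCc9ccccc9)c(OCc9ccccc9)c5)c(OCc9ccccc9)c4 | intermediate (not isolated)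
15 | 3,4,5-tris(benzyloxy)-2-{3,5-bis(benzyloxy)-4-[3,4,5-tris(benzyloxy)phenoxy]phenoxy}phenol (E–G phenol) | Oc4cc(OCc9ccccc9)c(OCc9ccccc9)c(OCc9ccccc9)c4Oc4cc(OCc9ccccc9)c(Oc5cc(OCc9ccccc9)c(OCc9ccccc9)c(OCc9ccccc9)c5)c(OCc9ccccc9)c4 | intermediate
16 | 3,5-bis(benzyloxy)-4-(aryloxy)benzaldehyde, aryloxy = phenoxy residue of 15 (rings D–G) | O=Cc3cc(OCc9ccccc9)c(Oc4cc(OCc9ccccc9)c(OCc9ccccc9)c(OCc9ccccc9)c4Oc4cc(OCc9ccccc9)c(Oc5cc(OCc9ccccc9)c(OCc9ccccc9)c(OCc9ccccc9)c5)c(OCc9ccccc9)c4)c(OCc9ccccc9)c3 | intermediate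
17 | formate ester of 18 (formyloxy on C1 of ring D) | O=COc3cc(OCc9ccccc9)c(Oc4cc(OCc9ccccc9)c(OCc9ccccc9)c(OCc9ccccc9)c4Oc4cc(OCc9ccccc9)c(Oc5cc(OCc9ccccc9)c(OCc9ccccc9)c(OCc9ccccc9)c5)c(OCc9ccccc9)c4)c(OCc9ccccc9)c3 | intermediate (not isolated)
18 | 3,5-bis(benzyloxy)-4-(aryloxy)phenol, aryloxy = phenoxy residue of 15 (D–G phenol) | Oc3cc(OCc9ccccc9)c(Oc4cc(OCc9ccccc9)c(OCc9ccccc9)c(OCc9ccccc9)c4Oc4cc(OCc9ccccc9)c(Oc5cc(OCc9ccccc9)c(OCc9ccccc9)c(OCc9ccccc9)c5)c(OCc9ccccc9)c4)c(OCc9ccccc9)c3 | intermediate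
19 | 3,4,5-tris(benzyloxy)-2-(aryloxy)benzaldehyde, aryloxy = phenoxy residue of 18 (rings C–G) | O=Cc3cc(OCc9ccccc9)c(OCc9ccccc9)c(OCc9ccccc9)c3Oc3cc(OCc9ccccc9)c(Oc4cc(OCc9ccccc9)c(OCc9ccccc9)c(OCc9ccccc9)c4Oc4cc(OCc9ccccc9)c(Oc5cc(OCc9ccccc9)c(OCc9ccccc9)c(OCc9ccccc9)c5)c(OCc9ccccc9)c4)c(OCc9ccccc9)c3 | intermediate
20 | formate ester of 21 (formyloxy on C1 of ring C) | O=COc3cc(OCc9ccccc9)c(OCc9ccccc9)c(OCc9ccccc9)c3Oc3cc(OCc9ccccc9)c(Oc4cc(OCc9ccccc9)c(OCc9ccccc9)c(OCc9ccccc9)c4Oc4cc(OCc9ccccc9)c(Oc5cc(OCc9ccccc9)c(OCc9ccccc9)c(OCc9ccccc9)c5)c(OCc9ccccc9)c4)c(OCc9ccccc9)c3 | intermediate (not isolated)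
21 | 3,4,5-tris(benzyloxy)-2-(aryloxy)phenol, aryloxy = phenoxy residue of 18 (C–G phenol) | Oc3cc(OCc9ccccc9)c(OCc9ccccc9)c(OCc9ccccc9)c3Oc3cc(OCc9ccccc9)c(Oc4cc(OCc9ccccc9)c(OCc9ccccc9)c(OCc9ccccc9)c4Oc4cc(OCc9ccccc9)c(Oc5cc(OCc9ccccc9)c(OCc9ccccc9)c(OCc9ccccc9)c5)c(OCc9ccccc9)c4)c(OCc9ccccc9)c3 | intermediate
22 | 3,5-bis(benzyloxy)-4-(aryloxy)benzaldehyde, aryloxy = phenoxy residue of 21 (rings B–G) | O=Cc2cc(OCc9ccccc9)c(Oc3cc(OCc9ccccc9)c(OCc9ccccc9)c(OCc9ccccc9)c3Oc3cc(OCc9ccccc9)c(Oc4cc(OCc9ccccc9)c(OCc9ccccc9)c(OCc9ccccc9)c4Oc4cc(OCc9ccccc9)c(Oc5cc(OCc9ccccc9)c(OCc9ccccc9)c(OCc9ccccc9)c5)c(OCc9ccccc9)c4)c(OCc9ccccc9)c3)c(OCc9ccccc9)c2 | intermediate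
23 | formate ester of 24 (formyloxy on C1 of ring B) | O=COc2cc(OCc9ccccc9)c(Oc3cc(OCc9ccccc9)c(OCc9ccccc9)c(OCc9ccccc9)c3Oc3cc(OCc9ccccc9)c(Oc4cc(OCc9ccccc9)c(OCc9ccccc9)c(OCc9ccccc9)c4Oc4cc(OCc9ccccc9)c(Oc5cc(OCc9ccccc9)c(OCc9ccccc9)c(OCc9ccccc9)c5)c(OCc9ccccc9)c4)c(OCc9ccccc9)c3)c(OCc9ccccc9)c2 | intermediate (not isolated)
24 | hexamer phenol, rings B–G, fifteen benzyl ethers, free hydroxyl on C1 of ring B | Oc2cc(OCc9ccccc9)c(Oc3cc(OCc9ccccc9)c(OCc9ccccc9)c(OCc9ccccc9)c3Oc3cc(OCc9ccccc9)c(Oc4cc(OCc9ccccc9)c(OCc9ccccc9)c(OCc9ccccc9)c4Oc4cc(OCc9ccccc9)c(Oc5cc(OCc9ccccc9)c(OCc9ccccc9)c(OCc9ccccc9)c5)c(OCc9ccccc9)c4)c(OCc9ccccc9)c3)c(OCc9ccccc9)c2 | intermediate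
25 | 2-chloro-N-methoxy-N-methylacetamide | CON(C)C(=O)CCl | starting material
26 | N-methoxy-N-methyl-2-(aryloxy)acetamide, aryloxy = phenoxy residue of 24 | CON(C)C(=O)COc2cc(OCc9ccccc9)c(Oc3cc(OCc9ccccc9)c(OCc9ccccc9)c(OCc9ccccc9)c3Oc3cc(OCc9ccccc9)c(Oc4cc(OCc9ccccc9)c(OCc9ccccc9)c(OCc9ccccc9)c4Oc4cc(OCc9ccccc9)c(Oc5cc(OCc9ccccc9)c(OCc9ccccc9)c(OCc9ccccc9)c5)c(OCc9ccccc9)c4)c(OCc9ccccc9)c3)c(OCc9ccccc9)c2 | intermediate
27 | methyl (E)-3-methoxybut-2-enoate | COC(=O)/C=C(/OC)C | starting material
28 | methyl (E)-3-(benzyloxy)but-2-enoate | COC(=O)/C=C(/OCc1ccccc1)C | intermediate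
29 | lithium 3-(benzyloxy)-1-methoxybuta-1,3-dien-1-olate (γ-dienolate of 28) | [Li+].[O-]C(OC)=CC(=C)OCc1ccccc1 | intermediate (not isolated)
30 | methyl (E)-6-(aryloxy)-3-(benzyloxy)-5-oxohex-2-enoate, aryloxy = phenoxy residue of 24 | COC(=O)/C=C(/OCc9ccccc9)CC(=O)COc2cc(OCc9ccccc9)c(Oc3cc(OCc9ccccc9)c(OCc9ccccc9)c(OCc9ccccc9)c3Oc3cc(OCc9ccccc9)c(Oc4cc(OCc9ccccc9)c(OCc9ccccc9)c(OCc9ccccc9)c4Oc4cc(OCc9ccccc9)c(Oc5cc(OCc9ccccc9)c(OCc9ccccc9)c(OCc9ccccc9)c5)c(OCc9ccccc9)c4)c(OCc9ccccc9)c3)c(OCc9ccccc9)c2 | intermediate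
31 | 2-(aryloxy)-5-(benzyloxy)cyclohex-4-ene-1,3-dione (racemic), aryloxy = phenoxy residue of 24 | O=C1C=C(OCc9ccccc9)CC(=O)C1Oc2cc(OCc9ccccc9)c(Oc3cc(OCc9ccccc9)c(OCc9ccccc9)c(OCc9ccccc9)c3Oc3cc(OCc9ccccc9)c(Oc4cc(OCc9ccccc9)c(OCc9ccccc9)c(OCc9ccccc9)c4Oc4cc(OCc9ccccc9)c(Oc5cc(OCc9ccccc9)c(OCc9ccccc9)c(OCc9ccccc9)c5)c(OCc9ccccc9)c4)c(OCc9ccccc9)c3)c(OCc9ccccc9)c2 | intermediate (not isolated)
32 | heptamer 2-(aryloxy)-5-(benzyloxy)benzene-1,3-diol, aryloxy = phenoxy residue of 24 (sixteen benzyl ethers) | Oc1cc(OCc9ccccc9)cc(O)c1Oc2cc(OCc9ccccc9)c(Oc3cc(OCc9ccccc9)c(OCc9ccccc9)c(OCc9ccccc9)c3Oc3cc(OCc9ccccc9)c(Oc4cc(OCc9ccccc9)c(OCc9ccccc9)c(OCc9ccccc9)c4Oc4cc(OCc9ccccc9)c(Oc5cc(OCc9ccccc9)c(OCc9ccccc9)c(OCc9ccccc9)c5)c(OCc9ccccc9)c4)c(OCc9ccccc9)c3)c(OCc9ccccc9)c2 | intermediate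
33 | CNP0292517.0, 2-[4-(2-{4-[2-{3,5-dihydroxy-4-(3,4,5-trihydroxyphenoxy)phenoxy}-3,4,5-trihydroxyphenoxy]-3,5-dihydroxyphenoxy}-3,4,5-trihydroxyphenoxy)-3,5-dihydroxyphenoxy]benzene-1,3,5-triol | Oc1cc(O)c(Oc2cc(O)c(Oc3cc(O)c(O)c(O)c3Oc3cc(O)c(Oc4cc(O)c(O)c(O)c4Oc4cc(O)c(Oc5cc(O)c(O)c(O)c5)c(O)c4)c(O)c3)c(O)c2)c(O)c1 | target

## Step count and least certain steps

Total: 21 steps. Longest linear sequence: 17 steps (6, 7, 8, 9, 10, 12, 13, 15, 16, 18, 19, 21, 22, 24, 26, 30, 32, 33; steps 4 to 17 and 19 to 21).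

**Step 20 (key step).** The chain may stay as its C4 enolate and close through oxygen faster than through C6, so that material is held as the pyranone and reopens only slowly. Alkoxide exchange at the enol ether carbon or intermolecular condensation of the large substrate may also compete with the six-membered closure. The fallback sets out from 24 and attaches ring A as a ready-made arene with the copper and peracid chemistry already used for rings B to F. Purchased 3,5-bis(benzyloxy)benzaldehyde F1 is brominated with NBS to 2-bromo-3,5-bis(benzyloxy)benzaldehyde F2, whose bromide lies between the formyl group and a benzyloxy group. Coupling of F2 with 24 (CuI, picolinic acid, K3PO4, DMSO) should give the heptamer aldehyde F3. Oxidation with mCPBA gives the heptamer formate F4, and methanolysis gives the heptamer phenol F5 (ring A with hydroxyl on C2 and benzyl ethers on C4 and C6; seventeen benzyl ethers). Hydrogenolysis over Pd/C returns to the route at 33.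

**Step 15 (and, for the same reason, step 11).** Oxidative addition of copper to a bromide flanked by two benzyloxy groups, with a phenoxide that itself has an ortho aryloxy group, may be so slow that protodebromination of 9 and oxidative loss of the phenoxide take over. The fallback sets out from 7 and 21 and transfers the aryl group from trivalent iodine without a metal. Halogen exchange on 7 (NaI, CuI, trans-N,N'-dimethylcyclohexane-1,2-diamine, dioxane, 110 °C) gives methyl 3,5-bis(benzyloxy)-4-iodobenzoate F6. Oxidation with mCPBA and TsOH·H2O followed by 1,3,5-trimethoxybenzene gives [2,6-bis(benzyloxy)-4-(methoxycarbonyl)phenyl](2,4,6-trimethoxyphenyl)iodonium tosylate F7. The phenoxide of 21 (KOtBu, THF, rt) should take the more electron-poor aryl group from iodine, giving the hexamer methyl ester F8. Reduction with iBu2AlH gives the hexamer benzylic alcohol F9, and MnO2 returns to the route at 22.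

**Step 16 (and steps 8 and 12).** On these rings the para oxygen is a diaryl ether oxygen twisted by its two benzyloxy neighbours, so its donation is weak; hydride migration may then compete with aryl migration and lead to the benzoic acid. The fallback sets out from 22 and replaces the migrating hydrogen by a methyl group. MeMgBr gives the racemic hexamer 1-arylethanol F10, MnO2 the hexamer methyl ketone F11, and mCPBA the hexamer aryl acetate F12 (aryl migrates in preference to methyl). Methanolysis with K2CO3 returns to the route at 24.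

**Step 19.** The dienolate may act as a base toward the OCH2 protons of 26 instead of adding to the amide carbonyl, or some attack through the α-carbon may occur, so that 26 is recovered or the chain is branched. The fallback sets out from 26 and passes through the free diketo ester and its pyranone. The dianion of methyl acetoacetate (2 equiv LiN(iPr)2, THF) is acylated by 26 to give methyl 6-(aryloxy)-3,5-dioxohexanoate F13. DBU in toluene lactonises F13 to 6-(aryloxymethyl)-4-hydroxypyran-2-one F14, and BnBr with K2CO3 gives 6-(aryloxymethyl)-4-(benzyloxy)pyran-2-one F15. Ring opening with Mg(OMe)2 in MeOH returns to the route at 30, with the E geometry fixed by the ring.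

## Further compounds

F1 | step 20 | 3,5-bis(benzyloxy)benzaldehyde (purchased) | O=Cc1cc(OCc9ccccc9)cc(OCc9ccccc9)c1
F2 | step 20 | 2-bromo-3,5-bis(benzyloxy)benzaldehyde | O=Cc1cc(OCc9ccccc9)cc(OCc9ccccc9)c1Br
F3 | step 20 | heptamer aldehyde, 3,5-bis(benzyloxy)-2-(aryloxy)benzaldehyde, aryloxy = phenoxy residue of 24 | O=Cc1cc(OCc9ccccc9)cc(OCc9ccccc9)c1Oc2cc(OCc9ccccc9)c(Oc3cc(OCc9ccccc9)c(OCc9ccccc9)c(OCc9ccccc9)c3Oc3cc(OCc9ccccc9)c(Oc4cc(OCc9ccccc9)c(OCc9ccccc9)c(OCc9ccccc9)c4Oc4cc(OCc9ccccc9)c(Oc5cc(OCc9ccccc9)c(OCc9ccccc9)c(OCc9ccccc9)c5)c(OCc9ccccc9)c4)c(OCc9ccccc9)c3)c(OCc9ccccc9)c2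
F4 | step 20 | heptamer formate, 3,5-bis(benzyloxy)-2-(aryloxy)phenyl formate | O=COc1cc(OCc9ccccc9)cc(OCc9ccccc9)c1Oc2cc(OCc9ccccc9)c(Oc3cc(OCc9ccccc9)c(OCc9ccccc9)c(OCc9ccccc9)c3Oc3cc(OCc9ccccc9)c(Oc4cc(OCc9ccccc9)c(OCc9ccccc9)c(OCc9ccccc9)c4Oc4cc(OCc9ccccc9)c(Oc5cc(OCc9ccccc9)c(OCc9ccccc9)c(OCc9ccccc9)c5)c(OCc9ccccc9)c4)c(OCc9ccccc9)c3)c(OCc9ccccc9)c2
F5 | step 20 | heptamer phenol, 3,5-bis(benzyloxy)-2-(aryloxy)phenol (seventeen benzyl ethers) | Oc1cc(OCc9ccccc9)cc(OCc9ccccc9)c1Oc2cc(OCc9ccccc9)c(Oc3cc(OCc9ccccc9)c(OCc9ccccc9)c(OCc9ccccc9)c3Oc3cc(OCc9ccccc9)c(Oc4cc(OCc9ccccc9)c(OCc9ccccc9)c(OCc9ccccc9)c4Oc4cc(OCc9ccccc9)c(Oc5cc(OCc9ccccc9)c(OCc9ccccc9)c(OCc9ccccc9)c5)c(OCc9ccccc9)c4)c(OCc9ccccc9)c3)c(OCc9ccccc9)c2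
F6 | step 15 | methyl 3,5-bis(benzyloxy)-4-iodobenzoate | COC(=O)c1cc(OCc9ccccc9)c(I)c(OCc9ccccc9)c1
F7 | step 15 | [2,6-bis(benzyloxy)-4-(methoxycarbonyl)phenyl](2,4,6-trimethoxyphenyl)iodonium tosylate | COC(=O)c1cc(OCc9ccccc9)c([I+]c2c(OC)cc(OC)cc2OC)c(OCc9ccccc9)c1.Cc1ccc(cc1)S(=O)(=O)[O-]
F8 | step 15 | hexamer methyl ester, methyl 3,5-bis(benzyloxy)-4-(aryloxy)benzoate, aryloxy = phenoxy residue of 21 | COC(=O)c2cc(OCc9ccccc9)c(Oc3cc(OCc9ccccc9)c(OCc9ccccc9)c(OCc9ccccc9)c3Oc3cc(OCc9ccccc9)c(Oc4cc(OCc9ccccc9)c(OCc9ccccc9)c(OCc9ccccc9)c4Oc4cc(OCc9ccccc9)c(Oc5cc(OCc9ccccc9)c(OCc9ccccc9)c(OCc9ccccc9)c5)c(OCc9ccccc9)c4)c(OCc9ccccc9)c3)c(OCc9ccccc9)c2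
F9 | step 15 | hexamer benzylic alcohol, [3,5-bis(benzyloxy)-4-(aryloxy)phenyl]methanol | OCc2cc(OCc9ccccc9)c(Oc3cc(OCc9ccccc9)c(OCc9ccccc9)c(OCc9ccccc9)c3Oc3cc(OCc9ccccc9)c(Oc4cc(OCc9ccccc9)c(OCc9ccccc9)c(OCc9ccccc9)c4Oc4cc(OCc9ccccc9)c(Oc5cc(OCc9ccccc9)c(OCc9ccccc9)c(OCc9ccccc9)c5)c(OCc9ccccc9)c4)c(OCc9ccccc9)c3)c(OCc9ccccc9)c2
F10 | step 16 | hexamer 1-arylethanol (racemic), 1-[3,5-bis(benzyloxy)-4-(aryloxy)phenyl]ethanol | CC(O)c2cc(OCc9ccccc9)c(Oc3cc(OCc9ccccc9)c(OCc9ccccc9)c(OCc9ccccc9)c3Oc3cc(OCc9ccccc9)c(Oc4cc(OCc9ccccc9)c(OCc9ccccc9)c(OCc9ccccc9)c4Oc4cc(OCc9ccccc9)c(Oc5cc(OCc9ccccc9)c(OCc9ccccc9)c(OCc9ccccc9)c5)c(OCc9ccccc9)c4)c(OCc9ccccc9)c3)c(OCc9ccccc9)c2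
F11 | step 16 | hexamer methyl ketone, 1-[3,5-bis(benzyloxy)-4-(aryloxy)phenyl]ethanone | CC(=O)c2cc(OCc9ccccc9)c(Oc3cc(OCc9ccccc9)c(OCc9ccccc9)c(OCc9ccccc9)c3Oc3cc(OCc9ccccc9)c(Oc4cc(OCc9ccccc9)c(OCc9ccccc9)c(OCc9ccccc9)c4Oc4cc(OCc9ccccc9)c(Oc5cc(OCc9ccccc9)c(OCc9ccccc9)c(OCc9ccccc9)c5)c(OCc9ccccc9)c4)c(OCc9ccccc9)c3)c(OCc9ccccc9)c2
F12 | step 16 | hexamer aryl acetate, 3,5-bis(benzyloxy)-4-(aryloxy)phenyl acetate | CC(=O)Oc2cc(OCc9ccccc9)c(Oc3cc(OCc9ccccc9)c(OCc9ccccc9)c(OCc9ccccc9)c3Oc3cc(OCc9ccccc9)c(Oc4cc(OCc9ccccc9)c(OCc9ccccc9)c(OCc9ccccc9)c4Oc4cc(OCc9ccccc9)c(Oc5cc(OCc9ccccc9)c(OCc9ccccc9)c(OCc9ccccc9)c5)c(OCc9ccccc9)c4)c(OCc9ccccc9)c3)c(OCc9ccccc9)c2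
F13 | step 19 | methyl 6-(aryloxy)-3,5-dioxohexanoate, aryloxy = phenoxy residue of 24 | COC(=O)CC(=O)CC(=O)COc2cc(OCc9ccccc9)c(Oc3cc(OCc9ccccc9)c(OCc9ccccc9)c(OCc9ccccc9)c3Oc3cc(OCc9ccccc9)c(Oc4cc(OCc9ccccc9)c(OCc9ccccc9)c(OCc9ccccc9)c4Oc4cc(OCc9ccccc9)c(Oc5cc(OCc9ccccc9)c(OCc9ccccc9)c(OCc9ccccc9)c5)c(OCc9ccccc9)c4)c(OCc9ccccc9)c3)c(OCc9ccccc9)c2
F14 | step 19 | 6-(aryloxymethyl)-4-hydroxypyran-2-one | O=c1cc(O)cc(COc2cc(OCc9ccccc9)c(Oc3cc(OCc9ccccc9)c(OCc9ccccc9)c(OCc9ccccc9)c3Oc3cc(OCc9ccccc9)c(Oc4cc(OCc9ccccc9)c(OCc9ccccc9)c(OCc9ccccc9)c4Oc4cc(OCc9ccccc9)c(Oc5cc(OCc9ccccc9)c(OCc9ccccc9)c(OCc9ccccc9)c5)c(OCc9ccccc9)c4)c(OCc9ccccc9)c3)c(OCc9ccccc9)c2)o1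
F15 | step 19 | 6-(aryloxymethyl)-4-(benzyloxy)pyran-2-one | O=c1cc(OCc9ccccc9)cc(COc2cc(OCc9ccccc9)c(Oc3cc(OCc9ccccc9)c(OCc9ccccc9)c(OCc9ccccc9)c3Oc3cc(OCc9ccccc9)c(Oc4cc(OCc9ccccc9)c(OCc9ccccc9)c(OCc9ccccc9)c4Oc4cc(OCc9ccccc9)c(Oc5cc(OCc9ccccc9)c(OCc9ccccc9)c(OCc9ccccc9)c5)c(OCc9ccccc9)c4)c(OCc9ccccc9)c3)c(OCc9ccccc9)c2)o1
A1 | alternative 1 | permethylated tris-ester (benzoyl groups of rings C, E and G on the C4 oxygens of rings B, D and F) | COc1cc(OC)c(Oc2cc(OC)c(OC(=O)c3cc(OC)c(OC)c(OC)c3Oc3cc(OC)c(OC(=O)c4cc(OC)c(OC)c(OC)c4Oc4cc(OC)c(OC(=O)c5cc(OC)c(OC)c(OC)c5)c(OC)c4)c(OC)c3)c(OC)c2)c(OC)c1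
A2 | alternative 1 | octadecamethyl ether of the target | COc1cc(OC)c(Oc2cc(OC)c(Oc3cc(OC)c(OC)c(OC)c3Oc3cc(OC)c(Oc4cc(OC)c(OC)c(OC)c4Oc4cc(OC)c(Oc5cc(OC)c(OC)c(OC)c5)c(OC)c4)c(OC)c3)c(OC)c2)c(OC)c1
A3 | alternative 2 | cyclopentadienylruthenium hexafluorophosphate complex of 2,5-dichloro-1,3-bis(benzyloxy)benzene, written as its components | Clc1cc(OCc9ccccc9)c(Cl)c(OCc9ccccc9)c1.[Ru+2].[cH-]1cccc1.F[P-](F)(F)(F)(F)F
A4 | alternative 2 | benzylated ring A to ring E pentamer phenol, free hydroxyl on C6 of ring E | C(c9ccccc9)Oc1cc(OCc9ccccc9)c(Oc2cc(OCc9ccccc9)c(Oc3cc(OCc9ccccc9)c(OCc9ccccc9)c(OCc9ccccc9)c3Oc3cc(OCc9ccccc9)c(Oc4cc(OCc9ccccc9)c(OCc9ccccc9)c(OCc9ccccc9)c4O)c(OCc9ccccc9)c3)c(OCc9ccccc9)c2)c(OCc9ccccc9)c1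
A5 | alternative 2 | cyclopentadienylruthenium hexafluorophosphate complex (on ring F) of the octadecabenzyl ether of the target, written as its components | C(c9ccccc9)Oc1cc(OCc9ccccc9)c(Oc2cc(OCc9ccccc9)c(Oc3cc(OCc9ccccc9)c(OCc9ccccc9)c(OCc9ccccc9)c3Oc3cc(OCc9ccccc9)c(Oc4cc(OCc9ccccc9)c(OCc9ccccc9)c(OCc9ccccc9)c4Oc4cc(OCc9ccccc9)c(Oc5cc(OCc9ccccc9)c(OCc9ccccc9)c(OCc9ccccc9)c5)c(OCc9ccccc9)c4)c(OCc9ccccc9)c3)c(OCc9ccccc9)c2)c(OCc9ccccc9)c1.[Ru+2].[cH-]1cccc1.F[P-](F)(F)(F)(F)F
A6 | alternative 3 | squaric acid dibenzyl ester, 3,4-bis(benzyloxy)cyclobut-3-ene-1,2-dione | O=C1C(=O)C(OCc9ccccc9)=C1OCc9ccccc9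
A7 | alternative 3 | 2,3-bis(benzyloxy)-4-(methoxymethoxy)-4-[(Z)-2-(aryloxy)vinyl]cyclobut-2-en-1-one, aryl = benzylated ring A–B dimer | O=C1C(OCc9ccccc9)=C(OCc9ccccc9)C1(OCOC)/C=C\Oc2c(OCc9ccccc9)cc(Oc3c(OCc9ccccc9)cc(OCc9ccccc9)cc3OCc9ccccc9)cc2OCc9ccccc9
A8 | alternative 3 | ring A–B–C trimer phenol with free C6 hydroxyl on ring C | Oc1c(OCc9ccccc9)c(OCc9ccccc9)c(OCOC)cc1Oc2c(OCc9ccccc9)cc(Oc3c(OCc9ccccc9)cc(OCc9ccccc9)cc3OCc9ccccc9)cc2OCc9ccccc9
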